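**Plan**
- **Cuts.** The fourteen O-methyl groups are removed last. The ether bonds A C-4–O, B C-4–O, C C-2–O and E C-4–O are cut at the aryl carbon. Each of these rings goes back to a halobenzaldehyde whose CHO later becomes the next phenol oxygen.
- **Enabling feature.** Ring D has oxygen at C-1, C-3 and C-5 and carries the ring E aryloxy group at C-4, between the two hydroxyls. Its six carbons are those of triacetic acid lactone (pyrone C-2 to C-6 plus the 6-CH2) with ArO on the terminal carbon. Cutting D C-3–C-4 therefore gives a 4-benzyloxy-6-(aryloxymethyl)-2-pyrone, and the crowded D C-4–O–E ether is made by an SN2 reaction at a CH2Cl group.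
- **Forward order.** F + E gives the E–F phenol, which is alkylated with the chloromethylpyrone. Ring D then closes by the pyrone-to-benzene switch. Methylation and debenzylation follow, ring C is added by Ullmann coupling, rings B and A by two SNAr/Baeyer–Villiger rounds, and BBr3 finishes the route.
- **Stereochemistry.** The target has no stereocentres. The only geometric element is the C=C bond of a transient ring-opened ester, and it is inherited from the pyrone ring.

Key step: step 6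

**Remarks**
- Rings A, B, D and E are numbered with C-4 as the carbon between the two hydroxyls and C-1 para to it. Ring C has C-1 at O–B and C-2 at O–D.
- EF-oxy = 3,5-dimethoxy-4-(3,4,5-trimethoxyphenoxy)phenoxy. DEF-oxy = 3,5-dimethoxy-4-(EF-oxy)phenoxy.
- Assumption: the five starting materials are taken as catalogue chemicals.

**Step 1**
Reactants: 1 4-hydroxy-6-methyl-2H-pyran-2-one (triacetic acid lactone); 2 benzyl bromide
Product: 3 4-(benzyloxy)-6-methyl-2H-pyran-2-one
Conditions: K2CO3, DMF, 50 °C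
Reagents that add atoms: none
Why: Williamson-type O-alkylation of the vinylogous acid, whose carbonate-derived anion should take up the benzyl group mainly at the 4-oxygen in a polar aprotic solvent, as is usual for this lactone.

**Step 2**
Reactants: 3 4-(benzyloxy)-6-methyl-2H-pyran-2-one
Product: 5 4-(benzyloxy)-6-(chloromethyl)-2H-pyran-2-one, via lithium dienolate 4 (not isolated)
Conditions: LiN(SiMe3)2, THF, −78 °C; cannulated into C2Cl6, THF, −78 °C
Reagents that add atoms: hexachloroethane, ClC(Cl)(Cl)C(Cl)(Cl)Cl; lithium bis(trimethylsilyl)amide, [Li+].C[Si](C)(C)[N-][Si](C)(C)C (lithium of 4 only)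
Why: Vinylogous enolate halogenation, modelled on the chlorination of 2,2,6-trimethyl-1,3-dioxin-4-one: the 6-methyl group is deprotonated and Cl+ is taken up at the exocyclic carbon because only that restores the pyrone, and this anionic route avoids the attack on the benzylic OCH2 that radical NBS bromination would risk.

**Step 3**
Reactants: 6 3,4,5-trimethoxyphenol; 7 4-fluoro-3,5-dimethoxybenzaldehyde
Product: 8 3,5-dimethoxy-4-(3,4,5-trimethoxyphenoxy)benzaldehyde
Conditions: Cs2CO3, DMSO, 120 °C, Ar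
Reagents that add atoms: none
Why: Nucleophilic aromatic substitution in which the para formyl group stabilises the Meisenheimer adduct, fluoride is the best leaving group, and the unhindered phenoxide approaches perpendicular to the ring so the flanking methoxy groups cost little.

**Step 4**
Reactants: 8 3,5-dimethoxy-4-(3,4,5-trimethoxyphenoxy)benzaldehyde
Product: 10 3,5-dimethoxy-4-(3,4,5-trimethoxyphenoxy)phenol (E–F phenol), via aryl formate 9 (not isolated)
Conditions: mCPBA, CH2Cl2, 0 °C to rt; aq. NaHCO3 wash; then K2CO3 (cat.), MeOH, rt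
Reagents that add atoms: mCPBA, OOC(=O)c1cccc(Cl)c1
Why: Baeyer–Villiger (Dakin-type) oxidation in which the trioxygenated aryl group migrates in preference to hydrogen, followed by methanolysis of the labile formate.

**Step 5**
Reactants: 10 E–F phenol; 5 4-(benzyloxy)-6-(chloromethyl)-2H-pyran-2-one
Product: 11 4-(benzyloxy)-6-[(EF-oxy)methyl]-2H-pyran-2-one
Conditions: K2CO3, DMF, 50 °C
Reagents that add atoms: none
Why: Williamson ether synthesis at a primary, allylic-type chloride, so the future D C-4–O–E ether forms by an unhindered SN2 reaction before ring D exists.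

**Step 6**
Reactants: 11 4-(benzyloxy)-6-[(EF-oxy)methyl]-2H-pyran-2-one
Product: 14 5-(benzyloxy)-2-(EF-oxy)benzene-1,3-diol, via keto enoate 12 (not isolated), via cyclohexenedione 13 (not isolated)
Conditions: NaOCH2Ph (1.0 M in BnOH, 4 equiv), 130 °C, Ar; then 1 M HCl, 0 °C
Reagents that add atoms: sodium benzyloxide, [Na+].[O-]Cc1ccccc1 (its benzyloxy group enters 12 and leaves again on closure to 13)
Why: Benzyloxide adds to the lactone carbonyl C-2 of 11 and the C-2–O-1 bond breaks, giving after proton transfer keto enoate 12, in which the benzyl ester and the CH2C(O)CH2OAr arm stay on the same side of the C=C bond because both were ring members (the descriptor is E only because OBn outranks carbon). Reversible deprotonation at C-6 of 12, acidified by the ketone and the aryloxy oxygen, gives the enolate that attacks the ester carbonyl in a 6-(enolendo)-exo-trig Claisen (Dieckmann-type) closure; loss of benzyloxide forms the D C-3–C-4 bond and dione 13, which enolises to the benzene ring of 14. The closest known reaction is the alkoxide- or Mg(OCH3)2-induced conversion of 4-methoxy-6-methyl-2-pyrone and its 6-alkyl relatives into phloroglucinol monoethers. The selectivity needed is carbon acylation from the terminal carbon: the more acidic C-4 methylene of 12 can only relactonise reversibly through oxygen or would have to form a four-membered ring, whereas the six-membered closure ends in a resorcinol bis-phenoxide and is the only irreversible exit. Benzyloxide in benzyl alcohol makes addition–elimination at the benzyloxy-bearing carbon and transesterification degenerate, so the single benzyl label at D C-1 is kept. No lasting stereocentre is formed, since C-2 of 13 becomes planar on enolisation.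

**Step 7**
Reactants: 14 5-(benzyloxy)-2-(EF-oxy)benzene-1,3-diol
Product: 15 5-(benzyloxy)-1,3-dimethoxy-2-(EF-oxy)benzene
Conditions: Me2SO4, K2CO3, acetone, reflux
Reagents that add atoms: dimethyl sulfate, COS(=O)(=O)OC
Why: Williamson O-methylation with a hard electrophile and a weak base, the usual conditions for keeping phloroglucinol-type phenoxides from alkylating at carbon.

**Step 8**
Reactants: 15 5-(benzyloxy)-1,3-dimethoxy-2-(EF-oxy)benzene
Product: 16 3,5-dimethoxy-4-(EF-oxy)phenol (D–E–F phenol)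
Conditions: H2 (1 atm), Pd/C, EtOAc–MeOH, rt
Reagents that add atoms: none
Why: Catalytic hydrogenolysis cleaves only the benzylic C–O bond, because methyl and diaryl ethers are inert under these conditions.

**Step 9**
Reactants: 16 D–E–F phenol; 17 2-bromo-3,4,5-trimethoxybenzaldehyde
Product: 18 3,4,5-trimethoxy-2-(DEF-oxy)benzaldehyde
Conditions: CuI (10 mol %), picolinic acid (20 mol %), K3PO4, DMSO, 90 °C, Ar
Reagents that add atoms: none
Why: Ligand-accelerated Ullmann diaryl ether coupling, helped by the ortho formyl group (it lowers electron density at C–Br and can hold copper) and by the two free ortho positions of phenol 16.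

**Step 10**
Reactants: 18 3,4,5-trimethoxy-2-(DEF-oxy)benzaldehyde
Product: 20 3,4,5-trimethoxy-2-(DEF-oxy)phenol (C–D–E–F phenol), via aryl formate 19 (not isolated)
Conditions: mCPBA, CH2Cl2, 0 °C to rt; aq. NaHCO3 wash; then K2CO3 (cat.), MeOH, rt
Reagents that add atoms: mCPBA, OOC(=O)c1cccc(Cl)c1
Why: Baeyer–Villiger oxidation in which the ortho aryloxy and para methoxy donors favour aryl migration, so the formyl carbon is replaced by the ring C C-1 oxygen next to the new ether.

**Step 11**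
Reactants: 20 C–D–E–F phenol; 7 4-fluoro-3,5-dimethoxybenzaldehyde
Product: 21 3,5-dimethoxy-4-[3,4,5-trimethoxy-2-(DEF-oxy)phenoxy]benzaldehyde
Conditions: Cs2CO3, DMSO, 120 °C, Ar
Reagents that add atoms: none
Why: The same formyl-activated nucleophilic aromatic substitution as in step 3; a Smiles-type shift of the neighbouring aryl group is not expected because ring D is electron-rich.

**Step 12**
Reactants: 21 3,5-dimethoxy-4-[3,4,5-trimethoxy-2-(DEF-oxy)phenoxy]benzaldehyde
Product: 23 3,5-dimethoxy-4-[3,4,5-trimethoxy-2-(DEF-oxy)phenoxy]phenol (B–C–D–E–F phenol), via aryl formate 22 (not isolated)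
Conditions: mCPBA, CH2Cl2, 0 °C to rt; aq. NaHCO3 wash; then K2CO3 (cat.), MeOH, rt
Reagents that add atoms: mCPBA, OOC(=O)c1cccc(Cl)c1
Why: Baeyer–Villiger oxidation and formate methanolysis as in step 4, on the same 4-aryloxy-3,5-dimethoxybenzaldehyde unit.

**Step 13**
Reactants: 23 B–C–D–E–F phenol; 7 4-fluoro-3,5-dimethoxybenzaldehyde
Product: 24 3,5-dimethoxy-4-{3,5-dimethoxy-4-[3,4,5-trimethoxy-2-(DEF-oxy)phenoxy]phenoxy}benzaldehyde
Conditions: Cs2CO3, DMSO, 120 °C, Ar
Reagents that add atoms: none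
Why: Nucleophilic aromatic substitution as in step 3, with a phenoxide that again has two free ortho positions; any aryloxide exchange on the product aldehyde is degenerate.

**Step 14**
Reactants: 24 3,5-dimethoxy-4-{3,5-dimethoxy-4-[3,4,5-trimethoxy-2-(DEF-oxy)phenoxy]phenoxy}benzaldehyde
Product: 26 3,5-dimethoxy-4-{3,5-dimethoxy-4-[3,4,5-trimethoxy-2-(DEF-oxy)phenoxy]phenoxy}phenol (tetradeca-O-methyl ether of the target), via aryl formate 25 (not isolated)
Conditions: mCPBA, CH2Cl2, 0 °C to rt; aq. NaHCO3 wash; then K2CO3 (cat.), MeOH, rt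
Reagents that add atoms: mCPBA, OOC(=O)c1cccc(Cl)c1
Why: Baeyer–Villiger oxidation and formate methanolysis as in step 4, delivering the ring A C-1 hydroxyl, which needs no protection before the last step.

**Step 15**
Reactants: 26 tetradeca-O-methyl ether of the target
Product: 27 CNP0270681.0 (hexamer A–B–C–D–E–F with all fifteen hydroxyls free)
Conditions: BBr3 (excess), CH2Cl2, −78 °C to rt, Ar; then degassed ice–water
Reagents that add atoms: none
Why: Lewis-acid ether cleavage in which bromide removes each boron-complexed methyl group by SN2 while the diaryl ether bonds offer no sp3 carbon and stay intact; air-free work-up protects the pyrogallol-type rings C and F.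

**Compound list**
1 | 4-hydroxy-6-methyl-2H-pyran-2-one | CC1=CC(O)=CC(=O)O1 | starting material
2 | benzyl bromide | BrCc1ccccc1 | starting material
3 | 4-(benzyloxy)-6-methyl-2H-pyran-2-one | CC1=CC(OCc2ccccc2)=CC(=O)O1 | intermediate
4 | lithium 4-(benzyloxy)-6-methylidene-6H-pyran-2-olate | [Li+].C=C1C=C(OCc2ccccc2)C=C([O-])O1 | intermediate
5 | 4-(benzyloxy)-6-(chloromethyl)-2H-pyran-2-one | ClCC1=CC(OCc2ccccc2)=CC(=O)O1 | intermediate
6 | 3,4,5-trimethoxyphenol | COc1cc(O)cc(OC)c1OC | starting material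
7 | 4-fluoro-3,5-dimethoxybenzaldehyde | COc1cc(C=O)cc(OC)c1F | starting material
8 | 3,5-dimethoxy-4-(3,4,5-trimethoxyphenoxy)benzaldehyde | O=Cc1cc(OC)c(Oc2cc(OC)c(OC)c(OC)c2)c(OC)c1 | intermediate
9 | 3,5-dimethoxy-4-(3,4,5-trimethoxyphenoxy)phenyl formate | O=COc1cc(OC)c(Oc2cc(OC)c(OC)c(OC)c2)c(OC)c1 | intermediate
10 | 3,5-dimethoxy-4-(3,4,5-trimethoxyphenoxy)phenol | Oc1cc(OC)c(Oc2cc(OC)c(OC)c(OC)c2)c(OC)c1 | intermediate
11 | 4-(benzyloxy)-6-{[3,5-dimethoxy-4-(3,4,5-trimethoxyphenoxy)phenoxy]methyl}-2H-pyran-2-one | O=C1C=C(OCc2ccccc2)C=C(COc2cc(OC)c(Oc3cc(OC)c(OC)c(OC)c3)c(OC)c2)O1 | intermediate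
12 | benzyl (2E)-3-(benzyloxy)-6-[3,5-dimethoxy-4-(3,4,5-trimethoxyphenoxy)phenoxy]-5-oxohex-2-enoate | O=C(OCc1ccccc1)/C=C(/OCc1ccccc1)CC(=O)COc1cc(OC)c(Oc2cc(OC)c(OC)c(OC)c2)c(OC)c1 | intermediate
13 | 5-(benzyloxy)-2-[3,5-dimethoxy-4-(3,4,5-trimethoxyphenoxy)phenoxy]cyclohex-4-ene-1,3-dione (racemic, transient) | O=C1C=C(OCc2ccccc2)CC(=O)C1Oc1cc(OC)c(Oc2cc(OC)c(OC)c(OC)c2)c(OC)c1 | intermediate
14 | 5-(benzyloxy)-2-[3,5-dimethoxy-4-(3,4,5-trimethoxyphenoxy)phenoxy]benzene-1,3-diol | Oc1cc(OCc2ccccc2)cc(O)c1Oc1cc(OC)c(Oc2cc(OC)c(OC)c(OC)c2)c(OC)c1 | intermediate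
15 | 5-(benzyloxy)-1,3-dimethoxy-2-[3,5-dimethoxy-4-(3,4,5-trimethoxyphenoxy)phenoxy]benzene | COc1cc(OCc2ccccc2)cc(OC)c1Oc1cc(OC)c(Oc2cc(OC)c(OC)c(OC)c2)c(OC)c1 | intermediate
16 | 3,5-dimethoxy-4-[3,5-dimethoxy-4-(3,4,5-trimethoxyphenoxy)phenoxy]phenol | COc1cc(O)cc(OC)c1Oc1cc(OC)c(Oc2cc(OC)c(OC)c(OC)c2)c(OC)c1 | intermediate
17 | 2-bromo-3,4,5-trimethoxybenzaldehyde | O=Cc1cc(OC)c(OC)c(OC)c1Br | starting material
18 | 3,4,5-trimethoxy-2-(DEF-oxy)benzaldehyde | O=Cc1cc(OC)c(OC)c(OC)c1Oc1cc(OC)c(Oc2cc(OC)c(Oc3cc(OC)c(OC)c(OC)c3)c(OC)c2)c(OC)c1 | intermediate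
19 | 3,4,5-trimethoxy-2-(DEF-oxy)phenyl formate | O=COc1cc(OC)c(OC)c(OC)c1Oc1cc(OC)c(Oc2cc(OC)c(Oc3cc(OC)c(OC)c(OC)c3)c(OC)c2)c(OC)c1 | intermediate
20 | 3,4,5-trimethoxy-2-(DEF-oxy)phenol | Oc1cc(OC)c(OC)c(OC)c1Oc1cc(OC)c(Oc2cc(OC)c(Oc3cc(OC)c(OC)c(OC)c3)c(OC)c2)c(OC)c1 | intermediate
21 | 3,5-dimethoxy-4-[3,4,5-trimethoxy-2-(DEF-oxy)phenoxy]benzaldehyde | O=Cc1cc(OC)c(Oc2cc(OC)c(OC)c(OC)c2Oc2cc(OC)c(Oc3cc(OC)c(Oc4cc(OC)c(OC)c(OC)c4)c(OC)c3)c(OC)c2)c(OC)c1 | intermediate
22 | 3,5-dimethoxy-4-[3,4,5-trimethoxy-2-(DEF-oxy)phenoxy]phenyl formate | O=COc1cc(OC)c(Oc2cc(OC)c(OC)c(OC)c2Oc2cc(OC)c(Oc3cc(OC)c(Oc4cc(OC)c(OC)c(OC)c4)c(OC)c3)c(OC)c2)c(OC)c1 | intermediate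
23 | 3,5-dimethoxy-4-[3,4,5-trimethoxy-2-(DEF-oxy)phenoxy]phenol | Oc1cc(OC)c(Oc2cc(OC)c(OC)c(OC)c2Oc2cc(OC)c(Oc3cc(OC)c(Oc4cc(OC)c(OC)c(OC)c4)c(OC)c3)c(OC)c2)c(OC)c1 | intermediate
24 | 3,5-dimethoxy-4-{3,5-dimethoxy-4-[3,4,5-trimethoxy-2-(DEF-oxy)phenoxy]phenoxy}benzaldehyde | O=Cc1cc(OC)c(Oc2cc(OC)c(Oc3cc(OC)c(OC)c(OC)c3Oc3cc(OC)c(Oc4cc(OC)c(Oc5cc(OC)c(OC)c(OC)c5)c(OC)c4)c(OC)c3)c(OC)c2)c(OC)c1 | intermediate
25 | 3,5-dimethoxy-4-{3,5-dimethoxy-4-[3,4,5-trimethoxy-2-(DEF-oxy)phenoxy]phenoxy}phenyl formate | O=COc1cc(OC)c(Oc2cc(OC)c(Oc3cc(OC)c(OC)c(OC)c3Oc3cc(OC)c(Oc4cc(OC)c(Oc5cc(OC)c(OC)c(OC)c5)c(OC)c4)c(OC)c3)c(OC)c2)c(OC)c1 | intermediate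
26 | 3,5-dimethoxy-4-{3,5-dimethoxy-4-[3,4,5-trimethoxy-2-(DEF-oxy)phenoxy]phenoxy}phenol | Oc1cc(OC)c(Oc2cc(OC)c(Oc3cc(OC)c(OC)c(OC)c3Oc3cc(OC)c(Oc4cc(OC)c(Oc5cc(OC)c(OC)c(OC)c5)c(OC)c4)c(OC)c3)c(OC)c2)c(OC)c1 | intermediate
27 | CNP0270681.0 | Oc1cc(O)c(Oc2cc(O)c(Oc3cc(O)c(O)c(O)c3Oc3cc(O)c(Oc4cc(O)c(Oc5cc(O)c(O)c(O)c5)c(O)c4)c(O)c3)c(O)c2)c(O)c1 | target

**Step count**
Total step count: 15.
Longest linear sequence: 13 steps (steps 3–15; the branch through steps 1, 2 and 5–15 is equally long).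

**Steps most likely to fail**

**Step 6.**
- What may go wrong: benzyloxide may add at pyrone C-6 instead of C-2 and drain material into an unreactive carboxylate. The opened chain may fragment by retro-Claisen scission between C-4 and C-5 of 12. Benzyloxide may transfer hydride to the ketone. Deprotonation at C-6 may be too slow, so that 12 only relactonises.
- Fallback: ring D is taken as a bought benzene ring rather than folded. Phenol 10 and fluoroaldehyde 7 (Cs2CO3, DMSO, 120 °C) should give 3,5-dimethoxy-4-(EF-oxy)benzaldehyde F1. mCPBA in CH2Cl2 should convert it into 3,5-dimethoxy-4-(EF-oxy)phenyl formate F2. Methanolysis (cat. K2CO3, MeOH) returns to the route at phenol 16.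

**Step 9.**
- What may go wrong: copper may insert only slowly into the electron-rich C–Br bond flanked on both sides. Protodebromination and air oxidation of the phenoxide then compete.
- Fallback: the halide coupling is replaced by an oxidative boronic acid coupling at room temperature. Bromide 17 is borylated (Miyaura borylation: B2pin2, Pd(dppf)Cl2, KOAc, dioxane, 90 °C) to 3,4,5-trimethoxy-2-(4,4,5,5-tetramethyl-1,3,2-dioxaborolan-2-yl)benzaldehyde F3. The pinacol is cleaved (NaIO4, NH4OAc, acetone–water) to (6-formyl-2,3,4-trimethoxyphenyl)boronic acid F4. A Chan–Evans–Lam coupling with phenol 16 (Cu(OAc)2, pyridine, 4 Å molecular sieves, air, CH2Cl2, rt) returns to the route at aldehyde 18.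

**Step 2.**
- What may go wrong: kinetic metalation and chlorination may occur at ring carbon C-3. Proton exchange between product and dienolate may lead to double chlorination.
- Fallback: the pyrone is built around the aryloxy carbon, so no halogenation is needed. Phenol 10 is alkylated with methyl bromoacetate (K2CO3, acetone) to methyl (EF-oxy)acetate F5. The dianion of methyl acetoacetate (NaH, then n-BuLi, THF, 0 °C) is acylated with it to methyl 6-(EF-oxy)-3,5-dioxohexanoate F6. DBU in refluxing toluene lactonises this to 4-hydroxy-6-[(EF-oxy)methyl]-2H-pyran-2-one F7. O-benzylation with 2 (K2CO3, DMF) returns to the route at pyrone 11.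

**Further compounds**
F1 | step 6 | 3,5-dimethoxy-4-[3,5-dimethoxy-4-(3,4,5-trimethoxyphenoxy)phenoxy]benzaldehyde | O=Cc1cc(OC)c(Oc2cc(OC)c(Oc3cc(OC)c(OC)c(OC)c3)c(OC)c2)c(OC)c1
F2 | step 6 | 3,5-dimethoxy-4-[3,5-dimethoxy-4-(3,4,5-trimethoxyphenoxy)phenoxy]phenyl formate | O=COc1cc(OC)c(Oc2cc(OC)c(Oc3cc(OC)c(OC)c(OC)c3)c(OC)c2)c(OC)c1
F3 | step 9 | 3,4,5-trimethoxy-2-(4,4,5,5-tetramethyl-1,3,2-dioxaborolan-2-yl)benzaldehyde | O=Cc1cc(OC)c(OC)c(OC)c1B1OC(C)(C)C(C)(C)O1
F4 | step 9 | (6-formyl-2,3,4-trimethoxyphenyl)boronic acid | O=Cc1cc(OC)c(OC)c(OC)c1B(O)O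
F5 | step 2 | methyl 2-[3,5-dimethoxy-4-(3,4,5-trimethoxyphenoxy)phenoxy]acetate | COC(=O)COc1cc(OC)c(Oc2cc(OC)c(OC)c(OC)c2)c(OC)c1
F6 | step 2 | methyl 6-[3,5-dimethoxy-4-(3,4,5-trimethoxyphenoxy)phenoxy]-3,5-dioxohexanoate | COC(=O)CC(=O)CC(=O)COc1cc(OC)c(Oc2cc(OC)c(OC)c(OC)c2)c(OC)c1
F7 | step 2 | 4-hydroxy-6-{[3,5-dimethoxy-4-(3,4,5-trimethoxyphenoxy)phenoxy]methyl}-2H-pyran-2-one | O=C1C=C(O)C=C(COc2cc(OC)c(Oc3cc(OC)c(OC)c(OC)c3)c(OC)c2)O1
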